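**Retrosynthetic overview**
- The target is traced back to an exocyclic α-alkylidene lactone (alkene migration into the lactone ring), and that to a 9β-allyl-9α-carbinol plus purchased α-methylene-γ-butyrolactone (cross-metathesis; the lactone ring is bought intact).
- The C9 carbinol comes from vinyl opening of a 9α,11-oxirane, made by α-face epoxidation of a 9-methylene compound, itself from Wittig methylenation of a C9 ketone; the 3β-oxygen comes from hydride reduction of a C3 ketone.
- The trans-decalin-3,9-dione comes from a linear dienone by lithium–ammonia reduction (sets 5α-H) and hydrogenation; the dienone comes from the cycloadduct by removing the sacrificial C6 oxygen through a dienyl triflate.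
- Key disconnection: ring A (C1–C5, C10) is formed by a catalytic enantioselective Diels–Alder reaction that makes C1–C10 and C4–C5, from 4-methyl-3-silyloxypenta-1,3-diene (C1–C4, both C4 methyls, O3) and 2,6-dimethyl-1,4-benzoquinone (ring B with the C8 and C10 methyls, O9 and a temporary O6). The enabling feature is that in ring B the C9 oxygen lies between methyl-bearing C8 and the quaternary, methyl-bearing C10, so C9=O is α to C10 and activates C5=C10 as dienophile, while in ring A the C3 oxygen next to the C4 gem-dimethyl is the retron of the 2-oxy-1,1-dimethyl diene.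
- Ring order: ring B and the butenolide ring are purchased; ring A is the only ring of the skeleton that is closed (step 2); the oxirane used later is a transient, non-skeletal ring.

Key step: step 2

Numbering: labdane numbering for all bicyclic compounds (ring A = C1–C5 and C10; ring B = C5–C10; side chain C11–C16; β = face of the C10 methyl); "11-nordrimane" = 4,4,8,10-tetramethyldecalin.
Assumption: the (R)-configured catalyst is taken to expose the face of the C5=C10 bond that leads to the 10β-methyl adduct, by extrapolation from this catalyst class with methyl-substituted quinone double bonds; if the sense were opposite, the (S)-catalyst would be used with no other change.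

**Step 1**
Reactants: 1 4-methylpent-1-en-3-one (isopropyl vinyl ketone)
Product: 2 4-methyl-3-(triisopropylsilyloxy)penta-1,3-diene
Conditions: TIPSOTf, Et3N, CH2Cl2, 0 °C to rt
Reagents that add atoms: triisopropylsilyl trifluoromethanesulfonate (TIPSOTf), CC(C)[Si](C(C)C)(C(C)C)OS(=O)(=O)C(F)(F)F
Why: Soft enolisation (silyl triflate/amine) at the only enolisable position of 1, the isopropyl methine, should give the cross-conjugated 2-silyloxy diene by the silyl enol ether formation used for 2-silyloxybutadienes from vinyl ketones; no stereocentre is formed.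

**Step 2**
Reactants: 2 4-methyl-3-(triisopropylsilyloxy)penta-1,3-diene; 3 2,6-dimethyl-1,4-benzoquinone
Product: 4 cis-fused 3-(triisopropylsilyloxy)-11-nordrima-2,7-diene-6,9-dione (5β-H/10β-CH3)
Conditions: (R)-oxazaborolidinium triflimide [(R)-3,3-diphenyl-1-(2-methylphenyl)tetrahydro-1H,3H-pyrrolo[1,2-c][1,3,2]oxazaborole·HN(SO2CF3)2, 20 mol %], CH2Cl2, −78 to −40 °C
Reagents that add atoms: none
Why: This is a Lewis-acid-catalysed normal-demand Diels–Alder reaction in which the cationic oxazaborolidine binds a quinone carbonyl and the electron-rich diene adds by an asynchronous concerted [4+2] path, the closest known type being the oxazaborolidinium-catalysed cycloaddition of 2-silyloxy-1,3-dienes to methyl-substituted 1,4-benzoquinones. Ring A is closed by intermolecular [4+2] cycloaddition that forms C1–C10 and C4–C5 suprafacially on both partners, so the ring fusion is cis. The quaternary centre C10 is set by the catalyst, which shields one face of the C5=C10 bond, whereas C5 is set cis to the C10 methyl by the suprafacial addition and is deliberately erased in step 3, so C10 is the only centre that must be controlled here. The step needs regioselectivity (C4 to C5, C1 to C10), and this is secured by the gem-dimethyl diene terminus, which cannot bond to the methyl-bearing quinone carbon without creating vicinal quaternary centres, whichever carbonyl carries the catalyst. Site selectivity is not an issue because the two quinone double bonds are homotopic, over-addition is not expected because the remaining C7=C8 bond of 4 is a non-quinoid trisubstituted enedione, and endo/exo has no stereochemical consequence because neither diene terminus is stereogenic.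

**Step 3**
Reactants: 4 cis-fused 3-(triisopropylsilyloxy)-11-nordrima-2,7-diene-6,9-dione
Product: 5 3-(triisopropylsilyloxy)-6-(trifluoromethylsulfonyloxy)-11-nordrima-2,5,7-trien-9-one (10β-CH3)
Conditions: KN(SiMe3)2, THF, −78 °C; PhN(SO2CF3)2, −78 to 0 °C
Reagents that add atoms: N-phenylbis(trifluoromethanesulfonimide), O=S(=O)(N(c1ccccc1)S(=O)(=O)C(F)(F)F)C(F)(F)F
Why: Kinetic deprotonation of the only α-hydrogen of the enedione (H-5; C7 is vinylic, C10 quaternary) and O-sulfonylation of the potassium enolate (enol triflate formation) should give the dienyl triflate, which makes C5 trigonal so that the cis fusion of 4 no longer matters and marks the C6 oxygen for removal, avoiding a base equilibration whose cis/trans outcome cannot be relied on for 6-oxo-4,4,10-trimethyldecalins.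

**Step 4**
Reactants: 5 dienyl triflate
Product: 6 3-(triisopropylsilyloxy)-11-nordrima-2,5,7-trien-9-one (10β-CH3)
Conditions: Pd(OAc)2 (5 mol %), PPh3, HCO2H, Et3N, DMF, 60 °C
Reagents that add atoms: none
Why: Palladium-catalysed formate reduction of an enol triflate (oxidative addition to zerovalent palladium, formate exchange, decarboxylation to the palladium hydride, reductive elimination) should replace C6–O by C6–H while tolerating the dienone and the silyl enol ether; no stereocentre is formed and 6 is used at once because 2,4-cyclohexadienones can dimerise.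

**Step 5**
Reactants: 6 linear dienone
Product: 7 trans-fused 3-(triisopropylsilyloxy)-11-nordrima-2,6-dien-9-one (5α-H/8β-CH3/10β-CH3)
Conditions: Li, NH3(l)/THF, t-BuOH (1 equiv), −78 °C; then solid NH4Cl
Reagents that add atoms: none
Why: Dissolving-metal (Birch-type) reduction of the linear dienone should protonate the δ-carbon C5 axially on the face opposite the axial C10 methyl, as in lithium–ammonia reductions of octalones, giving the trans fusion (5α-H) under kinetic rather than thermodynamic control, and the surviving C9 dienolate is protonated at C8 on quenching from the α-face (kinetic 8β-methyl, corrected in step 6).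

**Step 6**
Reactants: 7 trans-fused β,γ-enone
Product: 9 11-nordrimane-3,9-dione (5α-H/8α-CH3/10β-CH3), via 8β-methyl silyl enol ether 8 (not isolated)
Conditions: H2 (1 atm), Pd/C, EtOAc, rt; filter; 2 M HCl, THF, 40 °C
Reagents that add atoms: none
Why: Heterogeneous hydrogenation should saturate the disubstituted C6=C7 bond without touching the hindered silyl enol ether, and aqueous acid then hydrolyses the enol ether to the C3 ketone and equilibrates C8 through the C9 enol to the equatorial 8α-methyl epimer, which is free of the 1,3-diaxial interaction with the C10 methyl.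

**Step 7**
Reactants: 9 11-nordrimane-3,9-dione
Product: 10 3β-hydroxy-11-nordriman-9-one (5α-H/8α-CH3/10β-CH3)
Conditions: NaBH4, MeOH–CH2Cl2, −20 to 0 °C
Reagents that add atoms: none
Why: Chemoselective hydride reduction should occur at the C3 ketone because the C9 ketone is flanked by quaternary C10 and tertiary C8, and axial hydride delivery from the α-face, away from the axial 4β- and 10β-methyl groups, gives the equatorial 3β-alcohol.

**Step 8**
Reactants: 10 3β-hydroxy-11-nordriman-9-one
Product: 11 drim-9(11)-en-3β-ol (9-methylene; 5α-H/8α-CH3/10β-CH3)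
Conditions: Ph3PCH3Br, KOt-Bu (excess), toluene, 90 °C
Reagents that add atoms: methyltriphenylphosphonium bromide, C[P+](c1ccccc1)(c1ccccc1)c1ccccc1.[Br-]
Why: Wittig methylenation with excess non-stabilised ylide under forcing conditions, as used for 2,2,6-trisubstituted cyclohexanones, should convert the hindered C9 ketone into the exocyclic alkene with the hydroxyl carried as its alkoxide; the 8α-methyl configuration is the thermodynamic one under these basic conditions.

**Step 9**
Reactants: 11 drim-9(11)-en-3β-ol
Product: 12 9α,11-epoxydriman-3β-ol (spiro-oxirane, oxygen α, C11 β)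
Conditions: mCPBA, CH2Cl2, 0 °C
Reagents that add atoms: 3-chloroperoxybenzoic acid (mCPBA), OOC(=O)c1cccc(Cl)c1
Why: Peracid (Prilezhaev) epoxidation of the exocyclic alkene should occur from the α-face because the axial C10 methyl blocks the β-approach, which sets C9 with oxygen α (axial) and C11 β (equatorial).

**Step 10**
Reactants: 12 9α,11-epoxydriman-3β-ol
Product: 13 14,15,16-trinorlabd-12-ene-3β,9α-diol (9β-allyl carbinol)
Conditions: CH2=CHMgBr (excess), CuBr·SMe2 (20 mol %), THF, −30 to 0 °C; aq NH4Cl
Reagents that add atoms: vinylmagnesium bromide, C=C[Mg]Br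
Why: Copper-catalysed Grignard opening of the 1,1-disubstituted oxirane by SN2 attack at its unsubstituted carbon C11 leaves the C9–O bond untouched, so the 9α-configuration is retained and the homoallylic tertiary carbinol should result.

**Step 11**
Reactants: 13 14,15,16-trinorlabd-12-ene-3β,9α-diol
Product: 14 3β-acetoxy-14,15,16-trinorlabd-12-en-9α-ol
Conditions: Ac2O, pyridine, DMAP (cat.), CH2Cl2, 0 °C to rt
Reagents that add atoms: acetic anhydride, CC(=O)OC(C)=O
Why: Nucleophile-catalysed acylation should acetylate only the secondary equatorial 3β-hydroxyl, since the tertiary 9α-hydroxyl between C8 and quaternary C10 is too hindered to react.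

**Step 12**
Reactants: 14 3β-acetoxy-14,15,16-trinorlabd-12-en-9α-ol; 15 α-methylene-γ-butyrolactone (3-methylenedihydrofuran-2(3H)-one)
Product: 16 3β-acetoxy-9α-hydroxylabd-12(E)-en-16,15-olide
Conditions: 15 (5 equiv), second-generation Hoveyda–Grubbs catalyst RuCl2(H2IMes)(=CH-C6H4-2-O-i-Pr) (5 mol %), CH2Cl2, 40 °C
Reagents that add atoms: none
Why: Olefin cross-metathesis between the terminal alkene of 14 and the 1,1-disubstituted acrylate-type alkene of 15, a pairing known to give α-alkylidene-γ-butyrolactones with E preference, should join C12 to C13 with loss of ethene; no stereocentre is formed.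

**Step 13**
Reactants: 16 3β-acetoxy-9α-hydroxylabd-12(E)-en-16,15-olide
Product: 17 3β-acetoxy-9α-hydroxylabd-13-en-16,15-olide (CNP0117645.1)
Conditions: RuHCl(CO)(PPh3)3 (5 mol %), toluene, 100 °C
Reagents that add atoms: none
Why: Metal-hydride-catalysed double-bond migration (hydrometalation/β-hydride elimination) should move the exocyclic C12=C13 bond into the lactone ring, the conjugated endocyclic butenolide being the thermodynamic sink; no ring is opened and no stereocentre is touched.

**Compound list**
1 | 4-methylpent-1-en-3-one (isopropyl vinyl ketone) | C=CC(=O)C(C)C | starting material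
2 | 4-methyl-3-(triisopropylsilyloxy)penta-1,3-diene | C=CC(O[Si](C(C)C)(C(C)C)C(C)C)=C(C)C | intermediate
3 | 2,6-dimethyl-1,4-benzoquinone | CC1=CC(=O)C=C(C)C1=O | starting material
4 | cis-fused 3-(triisopropylsilyloxy)-11-nordrima-2,7-diene-6,9-dione (5β-H/10β-CH3) | CC(C)[Si](C(C)C)(C(C)C)OC1=CC[C@@]2(C)[C@H](C(=O)C=C(C)C2=O)C1(C)C | intermediate
5 | 3-(triisopropylsilyloxy)-6-(trifluoromethylsulfonyloxy)-11-nordrima-2,5,7-trien-9-one (10β-CH3) | CC(C)[Si](C(C)C)(C(C)C)OC1=CC[C@@]2(C)C(=C(OS(=O)(=O)C(F)(F)F)C=C(C)C2=O)C1(C)C | intermediate
6 | 3-(triisopropylsilyloxy)-11-nordrima-2,5,7-trien-9-one (10β-CH3) | CC(C)[Si](C(C)C)(C(C)C)OC1=CC[C@@]2(C)C(=CC=C(C)C2=O)C1(C)C | intermediate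
7 | trans-fused 3-(triisopropylsilyloxy)-11-nordrima-2,6-dien-9-one (5α-H/8β-CH3/10β-CH3) | CC(C)[Si](C(C)C)(C(C)C)OC1=CC[C@@]2(C)[C@@H](C=C[C@H](C)C2=O)C1(C)C | intermediate
8 | 3-(triisopropylsilyloxy)-11-nordrim-2-en-9-one (5α-H/8β-CH3/10β-CH3) | CC(C)[Si](C(C)C)(C(C)C)OC1=CC[C@@]2(C)[C@@H](CC[C@H](C)C2=O)C1(C)C | intermediate
9 | 11-nordrimane-3,9-dione (5α-H/8α-CH3/10β-CH3) | O=C1CC[C@@]2(C)[C@@H](CC[C@@H](C)C2=O)C1(C)C | intermediate
10 | 3β-hydroxy-11-nordriman-9-one (5α-H/8α-CH3/10β-CH3) | O[C@H]1CC[C@@]2(C)[C@@H](CC[C@@H](C)C2=O)C1(C)C | intermediate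
11 | drim-9(11)-en-3β-ol (5α-H/8α-CH3/10β-CH3) | O[C@H]1CC[C@@]2(C)[C@@H](CC[C@@H](C)C2=C)C1(C)C | intermediate
12 | 9α,11-epoxydriman-3β-ol | O[C@H]1CC[C@@]2(C)[C@@H](CC[C@@H](C)[C@]2(O3)C3)C1(C)C | intermediate
13 | 14,15,16-trinorlabd-12-ene-3β,9α-diol | O[C@H]1CC[C@@]2(C)[C@@H](CC[C@@H](C)[C@]2(O)CC=C)C1(C)C | intermediate
14 | 3β-acetoxy-14,15,16-trinorlabd-12-en-9α-ol | CC(=O)O[C@H]1CC[C@@]2(C)[C@@H](CC[C@@H](C)[C@]2(O)CC=C)C1(C)C | intermediate
15 | α-methylene-γ-butyrolactone (3-methylenedihydrofuran-2(3H)-one) | C=C1CCOC1=O | starting material
16 | 3β-acetoxy-9α-hydroxylabd-12(E)-en-16,15-olide | CC(=O)O[C@H]1CC[C@@]2(C)[C@@H](CC[C@@H](C)[C@]2(O)C/C=C3\CCOC3=O)C1(C)C | intermediate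
17 | 3β-acetoxy-9α-hydroxylabd-13-en-16,15-olide (CNP0117645.1) | CC(=O)O[C@H]1CC[C@@]2(C)[C@@H](CC[C@@H](C)[C@]2(O)CCC2=CCOC2=O)C1(C)C | target

**Step count**
Total step count: 13. Longest linear sequence: 13 steps (1 to 17); 3 and 15 are purchased and enter directly.

**Steps most likely to fail**
- Step 2. The Z-methyl on the C4 terminus of the diene disfavours the s-cis conformer, so acid-induced desilylation of 2 or a loss of facial selectivity may outrun the cycloaddition. Fallback, setting out from 2 and 3 and coming back at 4: catalyst control is given up. The cycloaddition is run without any acid under high pressure (12 kbar, CH2Cl2, rt), where the steric bias of the gem-dimethyl terminus and polarisation through the C9 carbonyl should give the same regiochemistry. The racemate, 4 together with the enantiomeric adduct F1, is then resolved by preparative chromatography on a cellulose tris(3,5-dimethylphenylcarbamate) stationary phase, and 4 continues at step 3.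
- Step 3. The C5 hydrogen is flanked by two fully substituted carbons, so the base may instead deprotonate the C8 methyl (γ-position) or fail to react, giving the wrong dienyl triflate or returning the enedione. Fallback, setting out from 4 and coming back at 6: the less hindered C6 carbonyl is reduced selectively (NaBH4, CeCl3·7H2O, MeOH, −78 °C; 1,2-reduction from the face away from C4) to the 6α-allylic alcohol F2. Anti-elimination of water across C5–C6 with Ph2S[OC(CF3)2Ph]2 (CH2Cl2, rt) then gives dienone 6 without passing through 5.
- Step 10. Substitution at the neopentyl-type C11 may be too slow, with competing Lewis-acid-induced rearrangement of the oxirane to the C11 aldehyde or halohydrin formation. Fallback, setting out from 12 and coming back at 13: the oxirane is opened without copper or magnesium halide by the slim sp-nucleophile LiC≡CH·H2NCH2CH2NH2 in DMSO at rt to give the homopropargylic diol F3. Semi-hydrogenation (H2, Pd/CaCO3 poisoned with Pb(OAc)2, quinoline, EtOAc) then gives 13.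

**Further compounds**
F1 | step 2 | enantiomer of adduct 4, cis-fused 3-(triisopropylsilyloxy)-11-nordrima-2,7-diene-6,9-dione (5α-H/10α-CH3) | CC(C)[Si](C(C)C)(C(C)C)OC1=CC[C@]2(C)[C@@H](C(=O)C=C(C)C2=O)C1(C)C
F2 | step 3 | cis-fused 6α-hydroxy-3-(triisopropylsilyloxy)-11-nordrima-2,7-dien-9-one (5β-H/10β-CH3) | CC(C)[Si](C(C)C)(C(C)C)OC1=CC[C@@]2(C)[C@H]([C@@H](O)C=C(C)C2=O)C1(C)C
F3 | step 10 | 14,15,16-trinorlabd-12-yne-3β,9α-diol | O[C@H]1CC[C@@]2(C)[C@@H](CC[C@@H](C)[C@]2(O)CC#C)C1(C)C
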